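## Structural features

Kukoamine A (C28H42N4O6) is an open-chain, achiral molecule. Its spermine backbone is numbered here N1–C2–C3–C4–N5–C6–C7–C8–C9–N10–C11–C12–C13–N14, and the terminal nitrogens N1 and N14 each carry a 3-(3,4-dihydroxyphenyl)propanoyl (dihydrocaffeoyl) group. The only rings are the two catechol benzene rings, joined to the chain through saturated CH2CH2C(=O) tethers; there is no stereocentre and no alkene geometry to control. The fragile groups are the two catechols, which air oxidises to ortho-quinones (quickly in base, where the molecule's own amines then attack the quinones). The two basic secondary amines N5 and N10 make the free compound very polar, metal-binding and hard to purify. The real difficulty is connectivity: four nitrogens of similar nucleophilicity sit in one flexible chain, the acyl groups must end up on N1 and N14 only, and a misplaced acyl group gives a constitutional isomer that is hard to remove. The key step exploits the twofold symmetry of the molecule, whose symmetry element passes through the midpoint of the C7–C8 bond of the central butane-1,4-diyl chain. Cutting this one C(sp3)–C(sp3) bond gives two identical halves, each with one amide nitrogen and one amine nitrogen, and each ending in N5–C6H2–C7H2•, the radical left when an N-substituted beta-alanine loses CO2. The C6–C7–carboxyl unit is in turn the retron of an aza-Michael addition to an acrylate, so each nitrogen can enter the synthesis already in its final role.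

## Logic of the disconnections

**11 to 10.**
- Bonds cut: the four aryl O–CH3 bonds and the two N–C(=O)O carbamate bonds at N5 and N10.
- Reason: the catechols and the free secondary amines are the only fragile and strongly polar groups, so they should appear in the last operation.
- Gain: 10 is neutral, stable to air and fit for silica gel.
- Demand: one reagent must cleave six groups of two kinds without touching the two secondary amides, and the product must be kept from oxygen once the pH rises.

**10 to 9 + 9 (key disconnection).**
- Bond cut: C7–C8, the C(sp3)–C(sp3) bond that the symmetry element bisects.
- Reason: it is the only single cut that gives two identical pieces. Each piece holds one amide nitrogen and one carbamate nitrogen whose roles were fixed when they were introduced, so the question of which of four nitrogens is acylated never arises.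
- Gain: the 14-atom chain falls to a 7-atom chain, the whole skeleton is finished in one bond formation, and only three skeletal building blocks (1, 2, 5) remain.
- Demand: a homocoupling at an unactivated primary carbon beta to nitrogen, without elimination, beside an easily oxidised 1,2-dimethoxyarene.
- Choice of manifold: the direct anodic (Kolbe) coupling of 8 would save one step, but its working potential lies well above that at which the arene is oxidised. The reductive, nickel-mediated form from the N-acyloxyphthalimide 9 is therefore taken.
- In one sentence, the route is the reductive decarboxylative homodimerisation of 9 across C7–C8. That sentence does not fit an acylation of the intact C3–C4–C3 tetraamine chain.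

**9 to 8.**
- Bond cut: the acyl C–O bond of the N-acyloxyphthalimide group.
- Reason: the group is only the electron-accepting handle for decarboxylation.
- Gain: a plain carboxylic acid.
- Demand: an esterification that leaves the secondary amide N–H alone.

**8 to 7.**
- Bond changed: the acid O–H is exchanged for an ester O–CH3.
- Reason: the carboxyl group must be masked while N5 is still a free amine, and it arrives as an ester in the step before.
- Gain: none in size, but 7 comes straight from a conjugate addition.
- Demand: a hydrolysis that spares carbamate and amide and does not trigger a retro-Michael reaction.

**7 to 4 + 5 (through 6).**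
- Bonds cut: first the N5–C(=O) carbamate bond, then N5–C6.
- Reason: the beta-amino ester is the direct retron of an aza-Michael addition, which brings in C6, C7 and the sacrificial carboxyl carbon in one atom-economic step.
- Gain: 5 is a commodity chemical and 4 has only one reactive nitrogen.
- Demand: the primary amine must add once only, and the secondary amine 6 must be capped before it adds again.

**4 to 1 + 2 (through 3).**
- Bond cut: the N1–C(=O) amide bond.
- Reason: it leads to a commercial acid and a symmetric diamine whose two nitrogens are identical, so only a statistical question is left, not a chemoselectivity question.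
- Gain: both pieces are bought.
- Demand: monoacylation, secured by an excess of the cheap and volatile 2.

## Other disconnections considered

**Alternative 1:** (the first that comes to mind)
- Cut: both amide bonds N1–C(=O) and N14–C(=O), back to spermine A1 and two molecules of an activated acid such as 2,5-dioxopyrrolidin-1-yl 3-(3,4-dimethoxyphenyl)propanoate A2.
- Forward key step: twofold chemoselective N-acylation of the primary amino groups of A1 beside its two secondary amino groups.
- Ground for the chosen plan: the selectivity rests only on the modest steric difference between a primary and an unbranched secondary amine, and it must hold at two sites of one molecule. Every error gives a regioisomer or an over-acylated homologue as polar and basic as the wanted product, so the separation falls on the least tractable compounds of the synthesis. Temporary masking of N5 and N10 of A1 would make it safe, but it adds steps on very polar intermediates and cancels the advantage in length. The chosen plan never asks one molecule to discriminate between its own nitrogens.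

**Alternative 2:**
- Cut: N5–C4 and N10–C11, that is, two-directional growth from butane-1,4-diamine A3.
- Forward key step: double reductive amination of A3 with two molecules of 3-(3,4-dimethoxyphenyl)-N-(3-oxopropyl)propanamide A4. A redox-neutral variant would open two molecules of the cyclic imidate 2-[2-(3,4-dimethoxyphenyl)ethyl]-5,6-dihydro-4H-1,3-oxazine A5 at its C6 with A3, so that the amide appears as the C–N bond forms.
- Ground for the chosen plan: in both forms a primary amine becomes a more nucleophilic secondary amine that competes for the electrophile at both chain ends, so under- and over-alkylated polyamines must be expected together. A4 is a beta-amido aldehyde that can lose its amide by beta-elimination through its enol or enamine. A5 offers a second, harder site at C2, where a primary amine should add to form an amidine rather than substitute at C6. The forcing temperature that C6 attack would need also permits acyl migration between N1 and N5. The products are unprotected, and the step count is no lower because A4 and A5 must themselves be made.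

**Alternative 3:**
- Cut: N5–C6 and N10–C9 at the amide oxidation level. Two molecules of 4 are joined through a succinyl unit to the tetraamide N1,N4-bis{3-[3-(3,4-dimethoxyphenyl)propanamido]propyl}butanediamide A6.
- Forward key step: twofold reduction of the two inner carbonyl groups (C6 and C9) of A6.
- Ground for the chosen plan: A6 holds four secondary amides of nearly the same electronic and steric character, so a hydride or borane reagent has no basis for reducing only the inner pair. The half-acylated succinyl stage can also close to a five-membered imide instead of taking up the second amine. The outer acyl groups would then have to be introduced after the reduction, which returns the plan to the cut of alternative 1 with more steps.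

Key step: step 5

Assumption: kukoamine A is made as the free base shown by the SMILES string; it has no stereocentre and no stereogenic double bond, so no SMILES string below needs a stereodescriptor.

## Steps

Step 1
Reactants: 1 3-(3,4-dimethoxyphenyl)propanoic acid; 2 propane-1,3-diamine
Product: 4 N-(3-aminopropyl)-3-(3,4-dimethoxyphenyl)propanamide, via acylimidazole 3 (not isolated)
Conditions: CDI (1.0 equiv), THF, rt, 1 h; then added dropwise to 2 (8 equiv), THF, 0 °C to rt
Reagents that add atoms: 1,1'-carbonyldiimidazole, O=C(n1ccnc1)n1ccnc1 (gives the imidazol-1-yl group of 3, which is lost again on the way to 4)
Why: Amide formation through an acylimidazole (CDI activation), which acylates a primary amine cleanly at or below rt. Inverse addition into a large excess of the symmetric diamine 2 keeps 2 in excess over 4 at all times, so the second acylation is statistically suppressed; surplus 2 is volatile and any neutral bis-amide is removed by acid-base extraction.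

Step 2
Reactants: 4 N-(3-aminopropyl)-3-(3,4-dimethoxyphenyl)propanamide; 5 methyl acrylate
Product: 7 methyl 3-[(tert-butoxycarbonyl){3-[3-(3,4-dimethoxyphenyl)propanamido]propyl}amino]propanoate, via secondary amino ester 6 (not isolated)
Conditions: 5 (1.0 equiv), MeOH, 0 °C to rt, 16 h; then Boc2O (1.1 equiv), rt
Reagents that add atoms: di-tert-butyl dicarbonate, CC(C)(C)OC(=O)OC(=O)OC(C)(C)C
Why: Aza-Michael addition of a primary amine to an acrylate in a protic solvent, followed by carbamate formation in the same flask. The secondary amine 6 is more hindered than 4 and only one equivalent of 5 is offered, so mono-addition should dominate. Boc2O traps 6 before it can add again or revert, and any doubly alkylated tertiary amine stays basic and is washed out with dilute citric acid.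

Step 3
Reactants: 7 methyl 3-[(tert-butoxycarbonyl){3-[3-(3,4-dimethoxyphenyl)propanamido]propyl}amino]propanoate
Product: 8 3-[(tert-butoxycarbonyl){3-[3-(3,4-dimethoxyphenyl)propanamido]propyl}amino]propanoic acid
Conditions: LiOH·H2O (2 equiv), THF/H2O 3:1, rt; then 1 M HCl to pH 3, 0 °C
Reagents that add atoms: lithium hydroxide (its oxygen becomes the acid OH), [Li+].[OH-]
Why: Saponification of a methyl ester (BAc2). Secondary amide, tert-butyl carbamate and aryl ethers are inert to LiOH at rt, and a carbamate nitrogen is too poor a leaving group for a retro-Michael loss.

Step 4
Reactants: 8 3-[(tert-butoxycarbonyl){3-[3-(3,4-dimethoxyphenyl)propanamido]propyl}amino]propanoic acid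
Product: 9 1,3-dioxoisoindolin-2-yl 3-[(tert-butoxycarbonyl){3-[3-(3,4-dimethoxyphenyl)propanamido]propyl}amino]propanoate
Conditions: N-hydroxyphthalimide (1.1 equiv), DIC (1.1 equiv), DMAP (10 mol %), CH2Cl2, rt
Reagents that add atoms: N-hydroxyphthalimide, O=C1c2ccccc2C(=O)N1O
Why: Carbodiimide (Steglich-type) esterification gives the redox-active ester. The only remaining N–H is a secondary amide, which is not acylated under these conditions, and primary alkyl esters of this kind tolerate a quick filtration through silica gel.

Step 5
Reactants: 9 1,3-dioxoisoindolin-2-yl 3-[(tert-butoxycarbonyl){3-[3-(3,4-dimethoxyphenyl)propanamido]propyl}amino]propanoate (two molecules)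
Product: 10 di-tert-butyl butane-1,4-diylbis({3-[3-(3,4-dimethoxyphenyl)propanamido]propyl}carbamate)
Conditions: NiCl2·6H2O (20 mol %), 4,4',4''-tri-tert-butyl-2,2':6',2''-terpyridine (20 mol %), NaI (0.2 M), DMF (0.15 M in 9), undivided cell, sacrificial Zn anode, reticulated vitreous carbon cathode, constant current, 2 F per mol of 9, rt, Ar; work-up with cold 0.5 M HCl
Reagents that add atoms: none
Why: Nickel-electrocatalytic doubly decarboxylative C(sp3)–C(sp3) coupling of N-acyloxyphthalimides, a known reaction type for primary alkyl esters, is run here with one ester only. The cathode reduces the divalent nickel terpyridine complex to low-valent (monovalent or zerovalent) nickel, which passes one electron into the phthalimide unit of 9; N–O cleavage and loss of CO2 then give the primary radical (Boc)(R)N5–C6H2–C7H2•. This radical is captured by nickel, the alkylnickel species takes up a second radical, and reductive elimination from the trivalent dialkylnickel complex forms the C7–C8 bond of 10. In the known cross-coupling of two different esters the homodimer is the statistical by-product, whereas here both partners are the same, so every productive coupling gives 10 and no cross-selectivity is needed. No ring is closed and no stereocentre is formed. The selectivity needed is C–C coupling over hydrogen abstraction, beta-hydride elimination and beta-nitrogen elimination: the tridentate ligand leaves no free cis site on nickel for either elimination, N5 is a non-basic carbamate and a poor leaving group, and the radical is primary and unhindered, so its capture by nickel should outrun the slower 1,5- and 1,6-hydrogen shifts along the chain. Chemoselectivity is secured by the reductive manifold: the anode reaction is the dissolution of zinc, so no potential is reached at which the 1,2-dimethoxyarene is oxidised (the flaw of an anodic Kolbe coupling of 8), and aryl ether, secondary amide and carbamate are not reduced at the potential at which the nickel complex turns over.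

Step 6
Reactants: 10 di-tert-butyl butane-1,4-diylbis({3-[3-(3,4-dimethoxyphenyl)propanamido]propyl}carbamate)
Product: 11 kukoamine A, N,N'-[butane-1,4-diylbis(azanediylpropane-3,1-diyl)]bis[3-(3,4-dihydroxyphenyl)propanamide]
Conditions: BBr3 (12 equiv), CH2Cl2, −78 °C to rt; MeOH, 0 °C, repeated evaporation; degassed aq NaHCO3 to pH 8, reversed-phase C18, Ar
Reagents that add atoms: none
Why: Lewis-acid ether cleavage: BBr3 binds each aryl methyl ether oxygen and bromide attacks the methyl group (SN2), while the tert-butyl carbamates fragment under the same Lewis acid and the secondary amides only bind BBr3 reversibly. Methanolysis frees boron as volatile B(OMe)3, and exclusion of air from the neutralisation onward protects the catechols.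

## Compound list

1 | 3-(3,4-dimethoxyphenyl)propanoic acid | COc1ccc(CCC(=O)O)cc1OC | starting material
2 | propane-1,3-diamine | NCCCN | starting material
3 | 1-[3-(3,4-dimethoxyphenyl)propanoyl]-1H-imidazole | COc1ccc(CCC(=O)n2ccnc2)cc1OC | intermediate
4 | N-(3-aminopropyl)-3-(3,4-dimethoxyphenyl)propanamide | COc1ccc(CCC(=O)NCCCN)cc1OC | intermediate
5 | methyl acrylate (methyl prop-2-enoate) | C=CC(=O)OC | starting material
6 | methyl 3-({3-[3-(3,4-dimethoxyphenyl)propanamido]propyl}amino)propanoate | COc1ccc(CCC(=O)NCCCNCCC(=O)OC)cc1OC | intermediate
7 | methyl 3-[(tert-butoxycarbonyl){3-[3-(3,4-dimethoxyphenyl)propanamido]propyl}amino]propanoate | COc1ccc(CCC(=O)NCCCN(CCC(=O)OC)C(=O)OC(C)(C)C)cc1OC | intermediate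
8 | 3-[(tert-butoxycarbonyl){3-[3-(3,4-dimethoxyphenyl)propanamido]propyl}amino]propanoic acid | COc1ccc(CCC(=O)NCCCN(CCC(=O)O)C(=O)OC(C)(C)C)cc1OC | intermediate
9 | 1,3-dioxoisoindolin-2-yl 3-[(tert-butoxycarbonyl){3-[3-(3,4-dimethoxyphenyl)propanamido]propyl}amino]propanoate | COc1ccc(CCC(=O)NCCCN(CCC(=O)ON2C(=O)c3ccccc3C2=O)C(=O)OC(C)(C)C)cc1OC | intermediate
10 | di-tert-butyl butane-1,4-diylbis({3-[3-(3,4-dimethoxyphenyl)propanamido]propyl}carbamate) | COc1ccc(CCC(=O)NCCCN(CCCCN(CCCNC(=O)CCc2ccc(OC)c(OC)c2)C(=O)OC(C)(C)C)C(=O)OC(C)(C)C)cc1OC | intermediate
11 | kukoamine A | O=C(CCc1ccc(O)c(O)c1)NCCCNCCCCNCCCNC(=O)CCc1ccc(O)c(O)c1 | target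

## Step count and least certain steps

Total step count: 6. Longest linear sequence: 6 steps (1 to 11).

**Step 5 (key step).**
- The most likely failure is that the primary radical, or the alkylnickel species made from it, is quenched before the second carbon partner arrives.
- Quenching could occur by hydrogen abstraction from DMF, by an internal 1,5- or 1,6-hydrogen shift from C3–H or from the amide-activated C2–H, or by beta-hydride elimination. In each case the material ends as chain-terminated monomer.
- The cause is that C–C bond formation is second order in species held at a low stationary concentration. Hydrolysis of the active ester by wet electrolyte would add to the loss.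
- The fallback gives up the C7–C8 cut and makes the N5–C6 and N10–C9 bonds instead. It sets out from 4.
- 2-Nitrobenzenesulfonyl chloride and Et3N in CH2Cl2 give 3-(3,4-dimethoxyphenyl)-N-(3-{[(2-nitrophenyl)sulfonyl]amino}propyl)propanamide F1.
- Two equivalents of F1 are alkylated with 1,4-dibromobutane (K2CO3, DMF, 60 °C, Fukuyama alkylation) to N5,N10-bis[(2-nitrophenyl)sulfonyl]-tetra-O-methylkukoamine A F2. The once-alkylated nitrogen bears no N–H, so it cannot close a pyrrolidine ring.
- Thiophenol and K2CO3 in DMF remove both sulfonyl groups to give tetra-O-methylkukoamine A F3.
- F3 is demethylated under the conditions of step 6, and the fallback comes back to the route at 11.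

**Step 2.**
- The most likely failure is a second conjugate addition of the newly formed secondary amine to 5, together with partial reversal of the first addition before the carbamate is in place. The rate difference between the primary and the secondary amine is only moderate for an unhindered acrylate.
- The fallback blocks the second N–H before the conjugate addition. It sets out from 4.
- Reductive amination with benzaldehyde (NaBH(OAc)3, 1,2-dichloroethane) gives N-[3-(benzylamino)propyl]-3-(3,4-dimethoxyphenyl)propanamide F4.
- F4 has one N–H only and adds to 5 (MeOH, 50 °C) to give methyl 3-(benzyl{3-[3-(3,4-dimethoxyphenyl)propanamido]propyl}amino)propanoate F5.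
- Hydrogenolysis of F5 (H2, Pd(OH)2/C, MeOH) in the presence of Boc2O frees 6 and traps it at once, and the fallback comes back to the route at 7.

**Step 6.**
- Incomplete cleavage of the four ethers is one likely failure.
- Electrophilic tert-butylation of the electron-rich ring could occur, caused by the cation released from the carbamate under a strong Lewis acid.
- Boron could be retained on the catechols.
- The catechols could be oxidised during neutralisation, because the product is polar, basic and air-sensitive at the same time.
- The fallback separates the two kinds of cleavage and places a purifiable salt between them. It sets out from 10.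
- HCl in dioxane at rt removes both carbamates with no Lewis acid present and gives tetra-O-methylkukoamine A dihydrochloride F6, which can be purified by crystallisation or trituration.
- F6 is then demethylated with iodotrimethylsilane (Me3SiI, MeCN, 60 °C; then MeOH). Here the ether oxygen is silylated and iodide attacks the methyl group.
- Neutralisation under argon as in step 6 brings the fallback back to the route at 11.

**Step 1.**
- The most likely failure is a second acylation of the diamine, giving the symmetric bis-amide, if local excess of 3 builds up on addition. Some of the polar amine 4 may also be lost to the aqueous phase on extraction.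
- The fallback replaces statistics by a protecting group. It sets out from 1 (by way of 3).
- 3 is treated with one equivalent of commercial tert-butyl (3-aminopropyl)carbamate in THF to give tert-butyl {3-[3-(3,4-dimethoxyphenyl)propanamido]propyl}carbamate F7.
- F7 is cleaved with HCl in dioxane and freed with aqueous base, and the fallback comes back to the route at 4.

## Further compounds

F1 | step 5 | 3-(3,4-dimethoxyphenyl)-N-(3-{[(2-nitrophenyl)sulfonyl]amino}propyl)propanamide | COc1ccc(CCC(=O)NCCCNS(=O)(=O)c2ccccc2[N+](=O)[O-])cc1OC
F2 | step 5 | N5,N10-bis[(2-nitrophenyl)sulfonyl]-tetra-O-methylkukoamine A | COc1ccc(CCC(=O)NCCCN(CCCCN(CCCNC(=O)CCc2ccc(OC)c(OC)c2)S(=O)(=O)c2ccccc2[N+](=O)[O-])S(=O)(=O)c2ccccc2[N+](=O)[O-])cc1OC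
F3 | step 5 | tetra-O-methylkukoamine A | COc1ccc(CCC(=O)NCCCNCCCCNCCCNC(=O)CCc2ccc(OC)c(OC)c2)cc1OC
F4 | step 2 | N-[3-(benzylamino)propyl]-3-(3,4-dimethoxyphenyl)propanamide | COc1ccc(CCC(=O)NCCCNCc2ccccc2)cc1OC
F5 | step 2 | methyl 3-(benzyl{3-[3-(3,4-dimethoxyphenyl)propanamido]propyl}amino)propanoate | COc1ccc(CCC(=O)NCCCN(CCC(=O)OC)Cc2ccccc2)cc1OC
F6 | step 6 | tetra-O-methylkukoamine A dihydrochloride | COc1ccc(CCC(=O)NCCCNCCCCNCCCNC(=O)CCc2ccc(OC)c(OC)c2)cc1OC.Cl.Cl
F7 | step 1 | tert-butyl {3-[3-(3,4-dimethoxyphenyl)propanamido]propyl}carbamate | COc1ccc(CCC(=O)NCCCNC(=O)OC(C)(C)C)cc1OC
A1 | alternative 1 | spermine | NCCCNCCCCNCCCN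
A2 | alternative 1 | 2,5-dioxopyrrolidin-1-yl 3-(3,4-dimethoxyphenyl)propanoate | COc1ccc(CCC(=O)ON2C(=O)CCC2=O)cc1OC
A3 | alternative 2 | butane-1,4-diamine | NCCCCN
A4 | alternative 2 | 3-(3,4-dimethoxyphenyl)-N-(3-oxopropyl)propanamide | COc1ccc(CCC(=O)NCCC=O)cc1OC
A5 | alternative 2 | 2-[2-(3,4-dimethoxyphenyl)ethyl]-5,6-dihydro-4H-1,3-oxazine | COc1ccc(CCC2=NCCCO2)cc1OC
A6 | alternative 3 | N1,N4-bis{3-[3-(3,4-dimethoxyphenyl)propanamido]propyl}butanediamide | COc1ccc(CCC(=O)NCCCNC(=O)CCC(=O)NCCCNC(=O)CCc2ccc(OC)c(OC)c2)cc1OC
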